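**Retrosynthetic overview**
1. Target 18 comes from resorcylate 8 by forming a tertiary aryl–O–C(CH3)2CH=CH2 bond at the 4-oxygen twice. Each ether then passes its allyl unit by [3,3] shift to an ortho carbon (C3, C5) as a normal prenyl group and frees the 4-OH again.
2. Resorcylate 8 comes from ynone 5 and dimethyl malonate 6 by Michael addition and Claisen ring closure. This is the only ring made in the route (the resorcylate ring); the phenyl ring is bought.
3. Ynone 5 comes from 4-phenyl-1-butyne 1 and N-methoxy-N-methylacetamide 2.
4. The prenyl donor, carbonate 12, comes from 2-methylbut-3-en-2-ol 9 and di-tert-butyl dicarbonate 10.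

Assumption: the target has no stereocentre and no stereogenic alkene, so "single enantiomer" is taken to mean the single constitutional isomer drawn; no stereocontrol is needed.
Ring positions are numbered as in the target throughout (C1 ester, C2 OH, C3, C4 OH, C5, C6 phenethyl).

**Step 1**
Reactants: 1 4-phenyl-1-butyne; 2 N-methoxy-N-methylacetamide
Product: 5 6-phenylhex-3-yn-2-one, via lithium acetylide 3 (not isolated), via tetrahedral lithium adduct 4 (not isolated)
Conditions: n-BuLi (1.05 equiv), THF, −78 °C, 30 min; then 2 (1.2 equiv), −78 → 0 °C; inverse quench into cold 1 M HCl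
Reagents that add atoms: none
Why: Weinreb ketone synthesis, in which acetylide 3 adds once to the N-methoxy-N-methylamide to give the chelated adduct 4 that cannot over-add and collapses to the ynone only in the acidic quench, which also protonates the released amine before it can add to the ynone.

**Step 2**
Reactants: 5 6-phenylhex-3-yn-2-one; 6 dimethyl malonate
Product: 8 methyl 2,4-dihydroxy-6-(2-phenylethyl)benzoate, via Michael adduct 7 (not isolated)
Conditions: NaOMe (2.2 equiv), MeOH, 0 °C then reflux, 8 h; 1 M HCl to pH 2
Reagents that add atoms: none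
Why: Michael addition of sodiomalonate to the ynone β-carbon gives 7 (its E/Z isomers interconvert through the delocalised malonate anion), and intramolecular Claisen (Dieckmann-type) condensation of the methyl ketone enolate onto one ester, with loss of methanol, closes the six-membered ring, which is already at the arene oxidation level because the alkyne supplied the extra unsaturation and so enolises irreversibly to the resorcylate phenoxide.

**Step 3**
Reactants: 9 2-methylbut-3-en-2-ol; 10 di-tert-butyl dicarbonate
Product: 12 tert-butyl (2-methylbut-3-en-2-yl) carbonate, via lithium alkoxide 11 (not isolated)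
Conditions: n-BuLi (1.05 equiv), THF, 0 °C, 20 min; then 10 (1.1 equiv), 0 °C → rt, 3 h; H2O quench
Reagents that add atoms: none
Why: Acyl transfer from the anhydride to the tertiary lithium alkoxide (mixed carbonate formation) proceeds cleanly under basic conditions that do not ionise the tertiary allylic C–O bond.

**Step 4**
Reactants: 8 methyl 2,4-dihydroxy-6-(2-phenylethyl)benzoate; 12 tert-butyl (2-methylbut-3-en-2-yl) carbonate (two portions)
Product: 18 methyl 2,4-dihydroxy-3,5-bis(3-methylbut-2-en-1-yl)-6-(2-phenylethyl)benzoate, via 4-O-(1,1-dimethylallyl) ether 13 (not isolated), via 3-prenyl resorcylate 14 (not isolated), via 5-prenyl resorcylate 15 (not isolated), via 3-prenyl 4-O-(1,1-dimethylallyl) ether 16 (not isolated), via 5-prenyl 4-O-(1,1-dimethylallyl) ether 17 (not isolated)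
Conditions: 12 (1.2 equiv), Pd(PPh3)4 (5 mol %), PhMe, 0 °C, 2 h; Eu(fod)3 (10 mol %; fod = 6,6,7,7,8,8,8-heptafluoro-2,2-dimethyloctane-3,5-dionate), 70 °C, 4 h; cool to 0 °C, 12 (1.2 equiv), Pd(PPh3)4 (2 mol %), 2 h; 70 °C, 6 h
Reagents that add atoms: none
Why: Proposed new method: a temperature-cycled, oxygen-relayed ortho,ortho'-diprenylation in one flask, in which at 0 °C zerovalent palladium ionises 12 to a 1,1-dimethylallyl palladium cation and tert-butoxide (after loss of CO2), the only non-chelated phenoxide (O-4; the 2-OH is locked to the ester carbonyl by its hydrogen bond) attacks the more substituted allyl terminus to form the tertiary C–O bond of 13, and on warming with the oxophilic trivalent europium Lewis acid the ether undergoes an aromatic Claisen [3,3] shift that places a normal prenyl group on an ortho carbon and returns the free 4-OH for a second identical cycle; since both carbons ortho to O-4 must end up prenylated, the site filled first (mainly C3 to give 14 because the chelate fixes double-bond character in C3–C4, some C5 to give 15) does not matter and both streams converge on 18 through 16 and 17, and any palladium-induced re-ionisation of the ethers at 70 °C only returns the same ion pair, which can re-etherify or C-prenylate ortho through its CH2 terminus to the same products; the closest known reaction types are the palladium-catalysed reverse O-prenylation of phenols with tertiary allyl carbonates and the Eu(fod)3-catalysed aromatic Claisen rearrangement, each established as a separate single operation but not as an iterative relay through one phenolic oxygen of a free 2-hydroxybenzoate.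

**Compound list**
1 | 4-phenyl-1-butyne | C#CCCc1ccccc1 | starting material
2 | N-methoxy-N-methylacetamide | CC(=O)N(C)OC | starting material
3 | lithium 4-phenylbut-1-yn-1-ide | [Li]C#CCCc1ccccc1 | intermediate (not isolated)
4 | lithium 2-[methoxy(methyl)amino]-6-phenylhex-3-yn-2-olate (racemic) | CC(O[Li])(N(C)OC)C#CCCc1ccccc1 | intermediate (not isolated)
5 | 6-phenylhex-3-yn-2-one | CC(=O)C#CCCc1ccccc1 | intermediate
6 | dimethyl malonate | COC(=O)CC(=O)OC | starting material
7 | dimethyl 2-(5-oxo-1-phenylhex-3-en-3-yl)propanedioate (E/Z mixture, interconverting) | COC(=O)C(C(=O)OC)C(CCc1ccccc1)=CC(C)=O | intermediate (not isolated)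
8 | methyl 2,4-dihydroxy-6-(2-phenylethyl)benzoate | COC(=O)c1c(O)cc(O)cc1CCc1ccccc1 | intermediate
9 | 2-methylbut-3-en-2-ol | CC(C)(O)C=C | starting material
10 | di-tert-butyl dicarbonate | CC(C)(C)OC(=O)OC(=O)OC(C)(C)C | starting material
11 | lithium 2-methylbut-3-en-2-olate | CC(C)(O[Li])C=C | intermediate (not isolated)
12 | tert-butyl (2-methylbut-3-en-2-yl) carbonate | CC(C)(C)OC(=O)OC(C)(C)C=C | intermediate
13 | methyl 2-hydroxy-4-[(2-methylbut-3-en-2-yl)oxy]-6-(2-phenylethyl)benzoate | COC(=O)c1c(O)cc(OC(C)(C)C=C)cc1CCc1ccccc1 | intermediate (not isolated)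
14 | methyl 2,4-dihydroxy-3-(3-methylbut-2-en-1-yl)-6-(2-phenylethyl)benzoate | COC(=O)c1c(O)c(CC=C(C)C)c(O)cc1CCc1ccccc1 | intermediate (not isolated)
15 | methyl 2,4-dihydroxy-5-(3-methylbut-2-en-1-yl)-6-(2-phenylethyl)benzoate | COC(=O)c1c(O)cc(O)c(CC=C(C)C)c1CCc1ccccc1 | intermediate (not isolated)
16 | methyl 2-hydroxy-3-(3-methylbut-2-en-1-yl)-4-[(2-methylbut-3-en-2-yl)oxy]-6-(2-phenylethyl)benzoate | COC(=O)c1c(O)c(CC=C(C)C)c(OC(C)(C)C=C)cc1CCc1ccccc1 | intermediate (not isolated)
17 | methyl 2-hydroxy-5-(3-methylbut-2-en-1-yl)-4-[(2-methylbut-3-en-2-yl)oxy]-6-(2-phenylethyl)benzoate | COC(=O)c1c(O)cc(OC(C)(C)C=C)c(CC=C(C)C)c1CCc1ccccc1 | intermediate (not isolated)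
18 | methyl 2,4-dihydroxy-3,5-bis(3-methylbut-2-en-1-yl)-6-(2-phenylethyl)benzoate | COC(=O)c1c(O)c(CC=C(C)C)c(O)c(CC=C(C)C)c1CCc1ccccc1 | target

**Step count and risks**
Total step count: 4. Longest linear sequence: 3 (steps 1, 2, 4); step 3 is a one-step side branch.

Three steps most likely to fail:

Step 4 (the proposed relay). Risks are palladium-induced drift of the tertiary ethers to linear O-prenyl ethers, loss of the allyl unit as isoprene, binding of Eu(fod)3 by the salicylate unit, and an incomplete second cycle. The fallback sets out from 8 and comes back at 18, using the established three-operation prenyl installation with isolation at each stage. Resorcylate 8 is etherified at the 4-OH with 3-chloro-3-methylbut-1-yne (CuCl2·2H2O 1 mol %, DBU, MeCN, 0 °C) to give methyl 2-hydroxy-4-[(2-methylbut-3-yn-2-yl)oxy]-6-(2-phenylethyl)benzoate F1. Semi-hydrogenation (H2, Pd/CaCO3 poisoned with Pb(OAc)2, quinoline, EtOAc) gives ether 13, and thermal Claisen rearrangement (PhMe, 110 °C) gives 14 with some 15. The same three operations are repeated: 14 gives methyl 2-hydroxy-3-(3-methylbut-2-en-1-yl)-4-[(2-methylbut-3-yn-2-yl)oxy]-6-(2-phenylethyl)benzoate F2, then 16, then 18. Any 15 gives methyl 2-hydroxy-5-(3-methylbut-2-en-1-yl)-4-[(2-methylbut-3-yn-2-yl)oxy]-6-(2-phenylethyl)benzoate F3, then 17, then 18.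

Step 2 (ynone–malonate annulation). Risks are O-cyclisation of the adduct to a 2-pyranone instead of C-cyclisation, methoxide addition to the ynone, and ynone oligomerisation. The fallback sets out from 6 and comes back at 8 by the enone route followed by a separate oxidation. Dimethyl malonate 6 is condensed (NaOMe, MeOH, reflux) with (E)-6-phenylhex-3-en-2-one F4, itself made by a Wittig reaction of commercial 3-phenylpropanal with 1-(triphenylphosphoranylidene)propan-2-one (CH2Cl2, rt). This gives methyl trans-2-hydroxy-4-oxo-6-(2-phenylethyl)cyclohex-2-ene-1-carboxylate F5 (racemic), which is aromatised with Br2 in DMF (0 °C then 80 °C) to 8.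

Step 1 (ynone formation). Risks are conjugate addition of the liberated N,O-dimethylhydroxylamine to the ynone and incomplete acylation. The fallback sets out from 1 and comes back at 5 by addition then oxidation instead of acyl substitution. Acetylide 3 (from 1, n-BuLi, THF, −78 °C) is added to acetaldehyde to give 6-phenylhex-3-yn-2-ol F6 (racemic), which is oxidised with MnO2 (CH2Cl2, rt) to 5.

**Further compounds**
F1 | step 4 | methyl 2-hydroxy-4-[(2-methylbut-3-yn-2-yl)oxy]-6-(2-phenylethyl)benzoate | COC(=O)c1c(O)cc(OC(C)(C)C#C)cc1CCc1ccccc1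
F2 | step 4 | methyl 2-hydroxy-3-(3-methylbut-2-en-1-yl)-4-[(2-methylbut-3-yn-2-yl)oxy]-6-(2-phenylethyl)benzoate | COC(=O)c1c(O)c(CC=C(C)C)c(OC(C)(C)C#C)cc1CCc1ccccc1
F3 | step 4 | methyl 2-hydroxy-5-(3-methylbut-2-en-1-yl)-4-[(2-methylbut-3-yn-2-yl)oxy]-6-(2-phenylethyl)benzoate | COC(=O)c1c(O)cc(OC(C)(C)C#C)c(CC=C(C)C)c1CCc1ccccc1
F4 | step 2 | (E)-6-phenylhex-3-en-2-one | CC(=O)/C=C/CCc1ccccc1
F5 | step 2 | methyl trans-2-hydroxy-4-oxo-6-(2-phenylethyl)cyclohex-2-ene-1-carboxylate (racemic, one enantiomer drawn) | COC(=O)[C@H]1C(O)=CC(=O)C[C@@H]1CCc1ccccc1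
F6 | step 1 | 6-phenylhex-3-yn-2-ol (racemic) | CC(O)C#CCCc1ccccc1
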